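**Plan**

- Retrosynthesis: the N–CH2 and CH2–CH bonds of the six-membered lactam are cut first (formaldehyde, aza-Prins). Then follow the cis alkene of the seven-membered ring (metathesis), ring B (carbonylative coupling, Nazarov), the amide bond of the nine-membered lactam, the bond between the two quaternary carbons (Claisen) and the side-chain C–C bond (B-alkyl Suzuki).
- Enabling feature: in the nine-membered lactam the nitrogen and the quaternary carbon bearing CH2OAc stand 1,4 to each other. The target spans them by N–CH2–CH, whose CH is the cycloheptadiene ring carbon next to that quaternary carbon, so one carbon of formaldehyde can tie this alkene carbon to nitrogen.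
- Forward order: chain azide, then Z-allylic alcohol; enol ether with the ring A keto ester; Claisen; nine-membered lactam; ring B; seven-membered ring; six-membered lactam; hydrogenation.
- Stereochemistry: Evans syn-aldol (carbinol and methyl centres); (S)-but-3-en-2-ol relayed through a chair Claisen (both quaternary carbons); steric approach control (hydride for the ring-fusion CH, protonation for the CO2Me-bearing CH); the medium-ring tether (new lactam methine).

Key step: step 22

Remark: the β-keto ester made in step 10 is stereolabile at its ring methine and is used as the racemate (that carbon becomes sp2 in step 11); formaldehyde is introduced as paraformaldehyde.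

**Route**

Step 1
Reactants: 1 (S)-4-benzyl-3-propanoyl-1,3-oxazolidin-2-one; 2 acrolein
Product: 4 syn-aldol imide, via dibutylboron enolate 3 (not isolated)
Conditions: Bu2BOTf, iPr2NEt, CH2Cl2, −78 → 0 °C; then 2, −78 °C; pH 7 buffer, MeOH, H2O2, 0 °C
Reagents that add atoms: none
Why: Evans syn-aldol reaction in which the (Z)-boron enolate adds to acrolein through a closed chair transition state on the enolate face not shielded by the auxiliary benzyl group, which should set the carbinol and methyl centres as (2S,3R), syn.

Step 2
Reactants: 4 syn-aldol imide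
Product: 5 benzyl ether imide
Conditions: BnOC(=NH)CCl3, TfOH (cat.), CH2Cl2/cyclohexane, 0 → 23 °C
Reagents that add atoms: benzyl 2,2,2-trichloroacetimidate, N=C(OCc1ccccc1)C(Cl)(Cl)Cl
Why: Acid-catalysed O-benzylation with the trichloroacetimidate should etherify the β-hydroxy imide without the retro-aldol cleavage that a basic Williamson etherification would invite, and no stereocentre is touched.

Step 3
Reactants: 5 benzyl ether imide
Product: 6 (2R,3R)-3-(benzyloxy)-2-methylpent-4-en-1-ol
Conditions: LiBH4, MeOH, Et2O, 0 °C
Reagents that add atoms: none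
Why: Reductive cleavage of the N-acyl oxazolidinone, in which borohydride attacks the more electrophilic exocyclic carbonyl, should give the primary alcohol without epimerisation and release the auxiliary for recovery.

Step 4
Reactants: 6 (2R,3R)-3-(benzyloxy)-2-methylpent-4-en-1-ol
Product: 7 (3R,4R)-5-azido-3-(benzyloxy)-4-methylpent-1-ene
Conditions: (PhO)2P(O)N3, DIAD, PPh3, THF, 0 → 23 °C
Reagents that add atoms: diphenylphosphoryl azide, [N-]=[N+]=NP(=O)(Oc1ccccc1)Oc1ccccc1
Why: Mitsunobu azidation, an SN2 displacement of the primary oxyphosphonium by azide, installs the nitrogen without involving the neighbouring stereocentres.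

Step 5
Reactants: 8 (S)-but-3-en-2-ol; 9 2-bromoprop-2-enoic acid
Product: 10 (S)-but-3-en-2-yl 2-bromoprop-2-enoate
Conditions: DCC, DMAP (cat.), CH2Cl2, 0 °C
Reagents that add atoms: none
Why: Steglich esterification takes place at the carboxyl carbon, so the carbinol C–O bond and its (S) configuration are retained.

Step 6
Reactants: 7 (3R,4R)-5-azido-3-(benzyloxy)-4-methylpent-1-ene; 10 (S)-but-3-en-2-yl 2-bromoprop-2-enoate
Product: 12 2-alkylacrylate ester, via B-alkyl-9-BBN borane 11 (not isolated)
Conditions: 9-BBN, THF, 23 °C; then 10, PdCl2(dppf) (cat.), AsPh3, Cs2CO3, DMF/H2O, 23 °C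
Reagents that add atoms: none
Why: 9-BBN should hydroborate the terminal alkene anti-Markovnikov at room temperature without touching the azide, and the B-alkyl Suzuki–Miyaura coupling then joins the primary alkylborane to the sp2 C–Br bond, whose oxidative addition to zerovalent palladium is much faster than ionisation of the allylic ester.

Step 7
Reactants: 12 2-alkylacrylate ester
Product: 13 3-alkyl-5-methylbutenolide
Conditions: second-generation Hoveyda–Grubbs catalyst (cat.), toluene (5 mM), 80 °C
Reagents that add atoms: none
Why: Ring-closing metathesis between the 1,1-disubstituted acrylate and the vinyl group closes the five-membered lactone, which locks the acyl carbon cis to the carbinol carbon across the new trisubstituted alkene while the (S) centre is untouched.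

Step 8
Reactants: 13 3-alkyl-5-methylbutenolide
Product: 14 (Z)-ene-1,4-diol
Conditions: iBu2AlH, CH2Cl2, −78 → −20 °C; aq. potassium sodium tartrate
Reagents that add atoms: none
Why: 1,2-Reduction of the unsaturated lactone by the aluminium hydride opens the ring to the diol with the (Z) geometry inherited from the ring, and the azide is expected to survive at low temperature.

Step 9
Reactants: 14 (Z)-ene-1,4-diol
Product: 15 (Z)-hydroxy allylic acetate
Conditions: AcCl, 2,4,6-collidine, CH2Cl2, −78 °C
Reagents that add atoms: acetyl chloride, CC(Cl)=O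
Why: Kinetically selective acylation should acetylate the unhindered primary allylic hydroxyl and leave the secondary carbinol free for the next coupling.

Step 10
Reactants: 16 trimethyl ethane-1,1,2-tricarboxylate; 17 tert-butyl prop-2-enoate
Product: 19 ring A tert-butyl β-keto ester, via Michael adduct 18 (not isolated)
Conditions: NaH, THF, 0 → 65 °C; AcOH
Reagents that add atoms: none
Why: Tandem Michael–Dieckmann annulation in which the malonate anion adds to the acrylate and the resulting tert-butyl ester enolate closes on the CH2CO2Me carbonyl (5-exo-trig), driven by deprotonation of the β-keto ester, builds ring A with the geminal diester that keeps the future CO2Me carbon achiral for now.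

Step 11
Reactants: 15 (Z)-hydroxy allylic acetate; 19 ring A tert-butyl β-keto ester
Product: 20 allyl enol ether
Conditions: DIAD, PPh3 (added last), toluene, 0 → 23 °C
Reagents that add atoms: none
Why: Mitsunobu O-alkylation, in which the acidic β-keto ester attacks the oxyphosphonium through its enol oxygen (its carbon terminus is tertiary and hindered) with SN2 inversion, should turn the (S) carbinol into the (R)-configured enol ether, and adding the phosphine last to the azodicarboxylate keeps it from reducing the azide.

Step 12
Reactants: 20 allyl enol ether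
Product: 21 Claisen ketone
Conditions: toluene, 130 °C, sealed tube
Reagents that add atoms: none
Why: Claisen rearrangement ([3,3]-sigmatropic) through a chair transition state with the carbinol methyl pseudo-equatorial, in which the (R) C–O centre and the (Z) olefin dictate the bonding face of each terminus, should create both adjacent quaternary carbons in the target configuration and an (E)-propenyl group, the boat being disfavoured because it eclipses the substituents of the two fully substituted termini.

Step 13
Reactants: 21 Claisen ketone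
Product: 23 ring A enol triflate, via potassium enolate 22 (not isolated)
Conditions: KN(SiMe3)2, THF, −78 °C; then Comins' reagent, −78 → −20 °C
Reagents that add atoms: N-(5-chloropyridin-2-yl)-N-(trifluoromethylsulfonyl)trifluoromethanesulfonamide, Clc1ccc(N(S(=O)(=O)C(F)(F)F)S(=O)(=O)C(F)(F)F)nc1
Why: The ketone has a single enolisable α-CH2 and is deprotonated faster than the acetate, so kinetic enolate formation and O-triflation should give one enol triflate.

Step 14
Reactants: 23 ring A enol triflate
Product: 24 azido acid
Conditions: CF3CO2H/CH2Cl2 (1:4), 0 → 23 °C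
Reagents that add atoms: none
Why: Acidolysis of the tert-butyl ester (loss of 2-methylpropene) frees the quaternary carboxylic acid while methyl esters, acetate, benzyl ether, azide and enol triflate are stable to the acid.

Step 15
Reactants: 24 azido acid
Product: 27 nine-membered lactam enol triflate, via pentafluorophenyl ester 25 (not isolated), via amino pentafluorophenyl ester 26 (not isolated)
Conditions: C6F5OH, EDC·HCl, DMAP (cat.), CH2Cl2, 23 °C; then PMe3, THF/H2O (9:1), 1 mM, 45 °C
Reagents that add atoms: none
Why: Macrolactamisation in which the hindered acid is activated before the amine is unmasked by Staudinger reduction under high dilution, so that acylation is intramolecular, and the two adjacent quaternary carbons (Thorpe–Ingold effect) hold both chain ends gauche and should favour the nine-membered ring over oligomers.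

Step 16
Reactants: 27 nine-membered lactam enol triflate
Product: 28 cross-conjugated dienone
Conditions: CO (1 atm), Bu3SnCH=CH2, Pd(PPh3)4 (cat.), LiCl, THF, 55 °C
Reagents that add atoms: carbon monoxide, [C-]#[O+]; tributyl(vinyl)stannane, C=C[Sn](CCCC)(CCCC)CCCC
Why: Carbonylative Stille coupling (oxidative addition of the enol triflate, CO insertion, transmetalation with the vinylstannane) installs the vinyl ketone on the ring A alkene and creates no stereocentre.

Step 17
Reactants: 28 cross-conjugated dienone
Product: 29 bicyclic enone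
Conditions: BF3·OEt2, ClCH2CH2Cl, 60 °C
Reagents that add atoms: none
Why: Nazarov cyclisation, a conrotatory 4π electrocyclisation of the Lewis-acid-bound pentadienyl cation, closes ring B, and proton loss from the ring-fusion carbon should give the tetrasubstituted enone, which erases the transient stereocentre.

Step 18
Reactants: 29 bicyclic enone
Product: 31 ring B enol triflate, via silyl enol ether 30 (not isolated)
Conditions: [(Ph3P)CuH]6 (cat.), PhMe2SiH, toluene, 23 °C; then CsF, PhNTf2, MeOCH2CH2OMe, 23 °C
Reagents that add atoms: N-phenylbis(trifluoromethanesulfonimide), O=S(=O)(N(c1ccccc1)S(=O)(=O)C(F)(F)F)C(F)(F)F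
Why: Copper hydride conjugate reduction (1,4-hydrosilylation) should deliver hydride to the β-carbon from the face opposite the bulky acetoxymethyl-bearing quaternary carbon, setting the ring-fusion methine cis to the lactam carbonyl, and the regiodefined silyl enol ether is converted by fluoride and the triflimide into the enol triflate that fixes the tetrasubstituted alkene.

Step 19
Reactants: 31 ring B enol triflate
Product: 32 allyl propenyl triene
Conditions: Bu3SnCH2CH=CH2, Pd(PPh3)4 (cat.), LiCl, THF, 65 °C
Reagents that add atoms: allyltributylstannane, C=CC[Sn](CCCC)(CCCC)CCCC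
Why: Stille coupling of the enol triflate with the allylstannane gives the skipped diene, chloride and excess stannane favouring transmetalation over an intramolecular Heck reaction with the propenyl group.

Step 20
Reactants: 32 allyl propenyl triene
Product: 33 cycloheptadiene lactam geminal diester
Conditions: second-generation Grubbs catalyst (cat.), CH2Cl2 (2 mM), 40 °C
Reagents that add atoms: none
Why: Ring-closing metathesis between the propenyl group, which the nine-membered lactam holds near ring B, and the allyl group should close the seven-membered ring with loss of propene, the ring enforcing the cis alkene and the tetrasubstituted alkene staying inert.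

Step 21
Reactants: 33 cycloheptadiene lactam geminal diester
Product: 34 tetracyclic nine-membered lactam
Conditions: LiCl, H2O, DMSO, 140 °C
Reagents that add atoms: none
Why: Krapcho dealkoxycarbonylation generates an ester enolate whose kinetic protonation on the less hindered face (that of the lactam carbonyl and the ring-fusion hydrogen) should place CO2Me cis to the ring B CH2 and to the acetoxymethyl-bearing quaternary carbon, as in the target.

Step 22
Reactants: 34 tetracyclic nine-membered lactam; 35 formaldehyde
Product: 38 pentacyclic diene benzyl ether, via N-hydroxymethyl lactam 36 (not isolated), via N-acyliminium ion 37 (not isolated)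
Conditions: (CH2O)n, CF3CO2H, CH2Cl2, 0 → 23 °C
Reagents that add atoms: none
Why: Acid depolymerises paraformaldehyde and the lactam N–H adds to give the hemiaminal, which ionises to the N-acyliminium ion; its CH2 carbon is attacked by the cycloheptadiene carbon attached to the acetoxymethyl-bearing quaternary carbon, and the secondary cation so formed loses the neighbouring doubly allylic proton to give the diene conjugated with the tetrasubstituted alkene. The closest known reaction type is the N-acyliminium (aza-Prins) cyclisation of N-hydroxymethyl amides onto alkenes. The six-membered lactam closes in a 6-exo-trig mode with respect to the alkene (the iminium carbon is endocyclic), bridging nitrogen and the quaternary carbon 1,4 across the nine-membered ring. The new methine is controlled by the tether, because the iminium is held on the face of the seven-membered ring to which the lactam is fused and can bond only there, which is the target configuration. The step needs chemoselectivity for the disubstituted over the more electron-rich tetrasubstituted alkene and a single mode of proton loss; the first should be secured by the nine-membered ring, which anchors nitrogen over the quaternary carbon carrying the reacting alkene, and by the fact that attack on the tetrasubstituted alkene would have to build a quaternary centre next to an existing one, the second by the acidity of the doubly allylic CH2.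

Step 23
Reactants: 38 pentacyclic diene benzyl ether
Product: 39 target CNP0296366.1
Conditions: H2 (1 atm), 10% Pd/C, EtOAc, 23 °C
Reagents that add atoms: none
Why: Heterogeneous hydrogenation should saturate the accessible disubstituted alkene of the diene and hydrogenolyse the benzyl ether, while the tetrasubstituted ring-fusion alkene is too hindered to be reduced, and no stereocentre is formed or lost.

**Compound list**

1 | (S)-4-benzyl-3-propanoyl-1,3-oxazolidin-2-one | CCC(=O)N1[C@@H](Cc2ccccc2)COC1=O | starting material
2 | acrolein (prop-2-enal) | C=CC=O | starting material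
3 | (Z)-dibutylboron enolate of 1 (not isolated) | C/C=C(\OB(CCCC)CCCC)N1[C@@H](Cc2ccccc2)COC1=O | intermediate
4 | (S)-4-benzyl-3-[(2S,3R)-3-hydroxy-2-methylpent-4-enoyl]-1,3-oxazolidin-2-one | C=C[C@@H](O)[C@H](C)C(=O)N1[C@@H](Cc2ccccc2)COC1=O | intermediate
5 | (S)-4-benzyl-3-[(2S,3R)-3-(benzyloxy)-2-methylpent-4-enoyl]-1,3-oxazolidin-2-one | C=C[C@@H](OCc1ccccc1)[C@H](C)C(=O)N1[C@@H](Cc2ccccc2)COC1=O | intermediate
6 | (2R,3R)-3-(benzyloxy)-2-methylpent-4-en-1-ol | C=C[C@@H](OCc1ccccc1)[C@H](C)CO | intermediate
7 | (3R,4R)-5-azido-3-(benzyloxy)-4-methylpent-1-ene | C=C[C@@H](OCc1ccccc1)[C@H](C)CN=[N+]=[N-] | intermediate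
8 | (S)-but-3-en-2-ol | C=C[C@H](C)O | starting material
9 | 2-bromoprop-2-enoic acid | C=C(Br)C(=O)O | starting material
10 | (S)-but-3-en-2-yl 2-bromoprop-2-enoate | C=C[C@H](C)OC(=O)C(Br)=C | intermediate
11 | 9-[(3R,4R)-5-azido-3-(benzyloxy)-4-methylpentyl]-9-borabicyclo[3.3.1]nonane (not isolated) | B1(CC[C@@H](OCc2ccccc2)[C@H](C)CN=[N+]=[N-])C3CCCC1CCC3 | intermediate
12 | (S)-but-3-en-2-yl 2-[(3R,4R)-5-azido-3-(benzyloxy)-4-methylpentyl]prop-2-enoate | C=C[C@H](C)OC(=O)C(=C)CC[C@@H](OCc1ccccc1)[C@H](C)CN=[N+]=[N-] | intermediate
13 | (S)-3-[(3R,4R)-5-azido-3-(benzyloxy)-4-methylpentyl]-5-methylfuran-2(5H)-one | C[C@@H]1OC(=O)C(CC[C@@H](OCc2ccccc2)[C@H](C)CN=[N+]=[N-])=C1 | intermediate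
14 | (2Z,4S)-2-[(3R,4R)-5-azido-3-(benzyloxy)-4-methylpentyl]pent-2-ene-1,4-diol | C[C@H](O)/C=C(\CO)CC[C@@H](OCc1ccccc1)[C@H](C)CN=[N+]=[N-] | intermediate
15 | (2Z,4S)-2-[(3R,4R)-5-azido-3-(benzyloxy)-4-methylpentyl]-4-hydroxypent-2-en-1-yl acetate | C[C@H](O)/C=C(\COC(C)=O)CC[C@@H](OCc1ccccc1)[C@H](C)CN=[N+]=[N-] | intermediate
16 | trimethyl ethane-1,1,2-tricarboxylate | COC(=O)CC(C(=O)OC)C(=O)OC | starting material
17 | tert-butyl prop-2-enoate | C=CC(=O)OC(C)(C)C | starting material
18 | 4-tert-butyl 1,2,2-trimethyl butane-1,2,2,4-tetracarboxylate, formed as its sodium enolate (not isolated) | COC(=O)CC(CCC(=O)OC(C)(C)C)(C(=O)OC)C(=O)OC | intermediate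
19 | 3-tert-butyl 1,1-dimethyl 4-oxocyclopentane-1,1,3-tricarboxylate (racemic, stereolabile at C-3) | COC(=O)C1(C(=O)OC)CC(C(=O)OC(C)(C)C)C(=O)C1 | intermediate
20 | enol ether of 19 with the (R)-configured, (Z)-olefinic allyl group from 15 (carbinol carbon inverted) | COC(=O)C1(C(=O)OC)CC(C(=O)OC(C)(C)C)=C(O[C@H](C)/C=C(\COC(C)=O)CC[C@@H](OCc2ccccc2)[C@H](C)CN=[N+]=[N-])C1 | intermediate
21 | Claisen ketone: 4-oxocyclopentane-1,1,3-tricarboxylate (1,1-dimethyl, 3-tert-butyl) whose C-3 carries the quaternary carbon bearing CH2OAc, (E)-prop-1-enyl and the (3R,4R)-5-azido-3-(benzyloxy)-4-methylpentyl chain; both quaternary centres as in 39 | COC(=O)C1(C(=O)OC)C[C@](C(=O)C1)(C(=O)OC(C)(C)C)[C@](COC(C)=O)(/C=C/C)CC[C@@H](OCc2ccccc2)[C@H](C)CN=[N+]=[N-] | intermediate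
22 | potassium enolate of 21 (not isolated) | COC(=O)C1(C(=O)OC)C[C@](C([O-])=C1)(C(=O)OC(C)(C)C)[C@](COC(C)=O)(/C=C/C)CC[C@@H](OCc2ccccc2)[C@H](C)CN=[N+]=[N-].[K+] | intermediate
23 | ring A enol triflate of 21 (tert-butyl ester, azide) | COC(=O)C1(C(=O)OC)C[C@](C(OS(=O)(=O)C(F)(F)F)=C1)(C(=O)OC(C)(C)C)[C@](COC(C)=O)(/C=C/C)CC[C@@H](OCc2ccccc2)[C@H](C)CN=[N+]=[N-] | intermediate
24 | azido acid: 23 with the tert-butyl ester cleaved to CO2H | COC(=O)C1(C(=O)OC)C[C@](C(OS(=O)(=O)C(F)(F)F)=C1)(C(=O)O)[C@](COC(C)=O)(/C=C/C)CC[C@@H](OCc2ccccc2)[C@H](C)CN=[N+]=[N-] | intermediate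
25 | pentafluorophenyl ester of 24 (not isolated) | COC(=O)C1(C(=O)OC)C[C@](C(OS(=O)(=O)C(F)(F)F)=C1)(C(=O)Oc2c(F)c(F)c(F)c(F)c2F)[C@](COC(C)=O)(/C=C/C)CC[C@@H](OCc3ccccc3)[C@H](C)CN=[N+]=[N-] | intermediate
26 | amino pentafluorophenyl ester, azide of 25 reduced to NH2 (not isolated) | COC(=O)C1(C(=O)OC)C[C@](C(OS(=O)(=O)C(F)(F)F)=C1)(C(=O)Oc2c(F)c(F)c(F)c(F)c2F)[C@](COC(C)=O)(/C=C/C)CC[C@@H](OCc3ccccc3)[C@H](C)CN | intermediate
27 | nine-membered lactam spiro-fused to the ring A enol triflate; carries CH2OAc, (E)-propenyl, OBn, CH3 | COC(=O)C1(C(=O)OC)C[C@]2(C(OS(=O)(=O)C(F)(F)F)=C1)C(=O)NC[C@@H](C)[C@H](OCc3ccccc3)CC[C@@]2(COC(C)=O)/C=C/C | intermediate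
28 | dienone: 27 with OTf replaced by C(=O)CH=CH2 | COC(=O)C1(C(=O)OC)C[C@]2(C(C(=O)C=C)=C1)C(=O)NC[C@@H](C)[C@H](OCc3ccccc3)CC[C@@]2(COC(C)=O)/C=C/C | intermediate
29 | bicyclo[3.3.0]oct-1(5)-en-2-one (rings A and B, tetrasubstituted enone) spiro-fused to the nine-membered lactam | COC(=O)C1(C(=O)OC)C[C@]2(C3=C1CCC3=O)C(=O)NC[C@@H](C)[C@H](OCc4ccccc4)CC[C@@]2(COC(C)=O)/C=C/C | intermediate
30 | dimethylphenylsilyl enol ether of the reduced ketone, ring-fusion H cis to the lactam carbonyl (not isolated) | COC(=O)C1(C(=O)OC)C[C@]2(C3=C(O[Si](C)(C)c5ccccc5)CC[C@H]13)C(=O)NC[C@@H](C)[C@H](OCc4ccccc4)CC[C@@]2(COC(C)=O)/C=C/C | intermediate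
31 | ring B enol triflate with the tetrasubstituted alkene in its final position | COC(=O)C1(C(=O)OC)C[C@]2(C3=C(OS(=O)(=O)C(F)(F)F)CC[C@H]13)C(=O)NC[C@@H](C)[C@H](OCc4ccccc4)CC[C@@]2(COC(C)=O)/C=C/C | intermediate
32 | triene: 31 with OTf replaced by allyl | COC(=O)C1(C(=O)OC)C[C@]2(C3=C(CC=C)CC[C@H]13)C(=O)NC[C@@H](C)[C@H](OCc4ccccc4)CC[C@@]2(COC(C)=O)/C=C/C | intermediate
33 | tetracyclic nine-membered lactam with cyclohepta-1,4-diene, geminal dimethyl diester | COC(=O)C1(C(=O)OC)C[C@@]23C(=O)NC[C@@H](C)[C@H](OCc4ccccc4)CC[C@@]3(COC(C)=O)C=CCC5=C2[C@@H]1CC5 | intermediate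
34 | tetracyclic secondary nine-membered lactam with cyclohepta-1,4-diene, one CO2Me cis to the ring B CH2 (precursor of the key step) | COC(=O)[C@@H]1C[C@@]23C(=O)NC[C@@H](C)[C@H](OCc4ccccc4)CC[C@@]3(COC(C)=O)C=CCC5=C2[C@@H]1CC5 | intermediate
35 | formaldehyde (used as paraformaldehyde) | C=O | starting material
36 | N-hydroxymethyl derivative of 34 (not isolated) | COC(=O)[C@@H]1C[C@@]23C(=O)N(CO)C[C@@H](C)[C@H](OCc4ccccc4)CC[C@@]3(COC(C)=O)C=CCC5=C2[C@@H]1CC5 | intermediate
37 | N-methylidene N-acyliminium trifluoroacetate from 36 (not isolated) | COC(=O)[C@@H]1C[C@@]23C(=O)[N+](=C)C[C@@H](C)[C@H](OCc4ccccc4)CC[C@@]3(COC(C)=O)C=CCC5=C2[C@@H]1CC5.[O-]C(=O)C(F)(F)F | intermediate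
38 | pentacyclic conjugated diene, O-benzyl ether (product of the key step) | COC(=O)[C@@H]1C[C@@]23C(=O)N4C[C@@H](C=CC5=C2[C@@H]1CC5)[C@]3(COC(C)=O)CC[C@@H](OCc6ccccc6)[C@H](C)C4 | intermediate
39 | CNP0296366.1 | COC(=O)[C@@H]1C[C@@]23C(=O)N4C[C@@H](CCC5=C2[C@@H]1CC5)[C@]3(COC(C)=O)CC[C@@H](O)[C@H](C)C4 | target

**Step count**

Total: 23 steps. Longest linear sequence: 21 steps (steps 1–4, 6–9 and 11–23).

**Steps most likely to fail**

Step 12 (Claisen rearrangement). The relative configuration of the two quaternary carbons may erode if a boat transition state competes with the chair, and the azide may lose nitrogen at the temperature the hindered rearrangement needs. The fallback moves the rearrangement to the ester-enolate manifold and sets out from 15 and 16. Mitsunobu esterification of 15 with acrylic acid (inversion at the carbinol) gives the (R)-configured acrylate F1. Michael–Dieckmann annulation of F1 with 16, as in step 10, gives the allyl β-keto ester F2. Double soft enolisation (Me3SiOTf, Et3N) gives the bis(trimethylsilyl) ketene acetal F3, in which ring A is only spiro-attached to the pericyclic array. Its Ireland–Claisen (silyl Carroll-type) rearrangement near room temperature through the usual chair should give the silyl ester silyl enol ether F4. Treatment of F4 with CsF and PhNTf2 converts the silyl enol ether into the enol triflate, and aqueous work-up frees the acid, so the route is rejoined at 24.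

Step 15 (nine-membered lactamisation). Intermolecular acylation to dimers and oligomers may outrun the slow ring closure of a hindered active ester. The fallback replaces the direct closure by a ring expansion and sets out from 24. Debenzylation with BCl3 and pentamethylbenzene at −78 °C gives the hydroxy azido acid F5. Yamaguchi lactonisation onto the secondary hydroxyl closes the seven-membered azido lactone F6. Staudinger reduction gives the amino lactone F7, whose amine lies 1,3 to the lactone oxygen and should take over the acyl group through a six-membered cyclol (O-to-N acyl shift), expanding the ring to the nine-membered hydroxy lactam F8. Neutral benzylation with 2-benzyloxy-1-methylpyridinium triflate and MgO returns to 27.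

Step 22 (aza-Prins bridging). The iminium carbon may attack the more electron-rich tetrasubstituted alkene instead, abstract hydride from the doubly allylic CH2, or the cation may migrate before proton loss. The fallback forms the same two bonds by a radical and sets out from 34. N-Alkylation (NaH, chloromethyl phenyl sulfide) gives the N-(phenylsulfanylmethyl) lactam F9. With Bu3SnH and AIBN under slow addition, the α-amidomethyl radical should close 6-exo on the disubstituted alkene carbon next to the quaternary carbon; radicals add poorly to a fully substituted alkene carbon, and the tether again fixes the face. Reduction of the adduct radical gives the saturated O-benzyl ether F10, and hydrogenolysis as in step 23 returns to 39.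

**Further compounds**

F1 | step 12 | (R)-configured acrylate of the allylic alcohol 15 | C=CC(=O)O[C@H](C)/C=C(\COC(C)=O)CC[C@@H](OCc1ccccc1)[C@H](C)CN=[N+]=[N-]
F2 | step 12 | 1,1-dimethyl 4-oxocyclopentane-1,1,3-tricarboxylate whose C-3 ester is the allyl group of F1 (stereolabile at C-3) | COC(=O)C1(C(=O)OC)CC(C(=O)O[C@H](C)/C=C(\COC(C)=O)CC[C@@H](OCc2ccccc2)[C@H](C)CN=[N+]=[N-])C(=O)C1
F3 | step 12 | bis(trimethylsilyl) ketene acetal and dienol ether of F2 | COC(=O)C1(C(=O)OC)C/C(=C(/O[Si](C)(C)C)O[C@H](C)/C=C(\COC(C)=O)CC[C@@H](OCc2ccccc2)[C@H](C)CN=[N+]=[N-])C(O[Si](C)(C)C)=C1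
F4 | step 12 | rearranged trimethylsilyl ester with ring A trimethylsilyl enol ether, quaternary centres as in 21 | COC(=O)C1(C(=O)OC)C[C@](C(O[Si](C)(C)C)=C1)(C(=O)O[Si](C)(C)C)[C@](COC(C)=O)(/C=C/C)CC[C@@H](OCc2ccccc2)[C@H](C)CN=[N+]=[N-]
F5 | step 15 | hydroxy azido acid (24 without the benzyl group) | COC(=O)C1(C(=O)OC)C[C@](C(OS(=O)(=O)C(F)(F)F)=C1)(C(=O)O)[C@](COC(C)=O)(/C=C/C)CC[C@@H](O)[C@H](C)CN=[N+]=[N-]
F6 | step 15 | seven-membered azido lactone | COC(=O)C1(C(=O)OC)C[C@]2(C(OS(=O)(=O)C(F)(F)F)=C1)C(=O)O[C@@H]([C@H](C)CN=[N+]=[N-])CC[C@@]2(COC(C)=O)/C=C/C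
F7 | step 15 | seven-membered amino lactone | COC(=O)C1(C(=O)OC)C[C@]2(C(OS(=O)(=O)C(F)(F)F)=C1)C(=O)O[C@@H]([C@H](C)CN)CC[C@@]2(COC(C)=O)/C=C/C
F8 | step 15 | nine-membered hydroxy lactam (27 with OH in place of OBn) | COC(=O)C1(C(=O)OC)C[C@]2(C(OS(=O)(=O)C(F)(F)F)=C1)C(=O)NC[C@@H](C)[C@H](O)CC[C@@]2(COC(C)=O)/C=C/C
F9 | step 22 | N-(phenylsulfanylmethyl) derivative of 34 | COC(=O)[C@@H]1C[C@@]23C(=O)N(CSc4ccccc4)C[C@@H](C)[C@H](OCc5ccccc5)CC[C@@]3(COC(C)=O)C=CCC6=C2[C@@H]1CC6
F10 | step 22 | O-benzyl ether of 39 | COC(=O)[C@@H]1C[C@@]23C(=O)N4C[C@@H](CCC5=C2[C@@H]1CC5)[C@]3(COC(C)=O)CC[C@@H](OCc6ccccc6)[C@H](C)C4
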